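**Remark on the chemistry (assumption):** the inner 3-hydroxybutanoyl unit of the target is R and the terminal one S, so the two come from opposite enantiomeric series. tert-Butyl (R)-3-hydroxybutanoate (12) is assumed to be purchasable enantiopure, like its antipode.

## Analysis of the target

The target (22) is an open-chain tetraester whose only ring is a benzene ring: an (S)-3-hydroxybutanoyl unit acylates the hydroxyl of an (R)-3-hydroxybutanoyl unit, which acylates the side-chain oxygen of 2,4-dihydroxy-6-[(R)-2-hydroxypropyl]benzoic acid, whose carboxyl in turn esterifies O3 of (R)-3,4-dihydroxybutanoic acid. The four stereocentres are isolated secondary carbinol carbons, each separated from the next by an ester linkage and at least four atoms, so none can steer another and each has to come from an enantiopure building block. The sensitive groups are three β-acyloxy carbonyl units (E1cB loss of carboxylate under base), a free primary hydroxyl next to the aroylated secondary oxygen (1,2-acyl shift), a carboxyl that can lactonise onto that hydroxyl, and a resorcinol. The difficulty is therefore not the skeleton but the order and chemoselectivity of four ester bonds and the orthogonal masking of two carboxyl groups. The benzoic acid is flanked on both sides (oxygen at C2, CH2 at C6) and must nevertheless acylate a secondary β-hydroxy ester, and the endgame has to be neutral. The strategy rests on arene C6: in a 2,4-dioxygenated benzoic acid it carries the only C–H bond ortho to the carboxyl carbon. The chain on it, CH2–CH(O)–CH3 with R configuration, is (R)-propylene oxide (4) attached through its methylene carbon, with its oxygen placed to close a six-membered lactone onto the carboxyl.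

## Retrosynthetic reasoning

**22 from 21.** All five hydroxyl and carboxyl masks are benzyl groups, so the last operation cuts five O–CH2Ph bonds in one neutral hydrogenolysis. This keeps acid and base away from the finished polyester.

**21 from 16 and 19.** The bond cut is the C(=O)–O bond between the arene carboxyl carbon and O3 of the dihydroxybutanoate. It is cut here because it divides the molecule into the arene-plus-dimer acid 16 and the small alcohol 19, and because it is the most hindered ester, best made once on a fully elaborated acid. The forward reaction activates the acyl side (acid chloride 20), so the R centre of 19 is retained.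

**19 from 18 from 17.** The benzyl ester is reached by ester exchange from methyl ester 18. In 18 the C1–C2 bond and the ester are cut back to epoxide 17 by carbonylative opening at the terminal carbon. The stereocentre of 17 is not touched.

**16 from 15 from 8 and 14.** The allyl ester of 15 is the orthogonal mask of the arene carboxyl. The ester bond between the side-chain oxygen and the carbonyl of the inner hydroxybutanoate is then cut, giving alcohol 8 and dimer acid 14. Attaching the two hydroxybutanoates as one piece saves a protect–deprotect cycle on the arene fragment.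

**14 from 13 from 11 and 12; 11 from 10 from 9.** The dimer is cut at its internal ester into the benzyl-protected S acid 11 and the R alcohol 12, whose tert-butyl ester is removed by acid without touching the benzyl ether. Acid 11 comes from the chiral-pool ester 9 by O-benzylation to 10 and saponification.

**8 from 6 via 7.** Lactone 6 masks the carboxyl and the side-chain hydroxyl at once. Basic hydrolysis opens it to carboxylate 7, which is trapped by O-allylation before it can reclose.

**6 from 3 and 4.** Two bonds are cut: arene C6–CH2 and the lactone O–C(=O). This returns the whole side chain with its stereocentre to epoxide 4 and leaves acid 3, in which C6 is the only position the carboxylate can direct a metal to. The forward step must alkylate C6 at the epoxide methylene, giving hydroxy acid 5, and lactonise it.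

**3 from 2 from 1.** Perbenzylation of 1 gives 2, and cleavage of its benzyl ester gives 3.

## Alternatives that were turned down

**Alternative 1:** The arene itself and the hindered aryl ester are disconnected together. In the forward step, thermolysis of the diketo-dioxinone A1 gives an acylketene that the secondary hydroxyl of 19 captures. The resulting triketo ester closes the carbocycle by aldol reaction between the future arene C1 and C6 and aromatises to resorcylate A2.
- For: the ester at the hindered position is formed through an unencumbered ketene before the arene exists, and the phenols emerge free. On this point it is stronger than the chosen route, which must force a 2,6-disubstituted benzoyl electrophile onto 19 in step 13.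
- Against: A1 needs its own multistep synthesis through two Claisen-type C-acylations. Ketene generation near 110 °C and the basic aromatisation expose the β-acyloxy ester to elimination, and the triketo ester can also close to a pyranone. After A2 the silyl ether must be removed and 14 attached in the presence of two free phenols, which calls for extra protection.
- Comparison: the chosen route sets the C6–C bond and brings in the stereocentre in one catalytic step from two simple inputs, and it keeps the phenols masked until the end.

**Alternative 2:** The arene C1–C2 and C5–C6 bonds are cut. In the forward step, the ynoate A3, already carrying all four ester units, undergoes Diels–Alder reaction with diene A4 and aromatises by loss of the methoxy and silyl groups to A5.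
- For: convergence is maximal, the regiochemistry follows the polarity of both partners, and all esters are made on an unhindered alk-2-ynoic acid. On the hindered ester it is again stronger than the chosen route.
- Against: A3 is an internal, mono-activated ynoate and a sluggish dienophile. The heat it needs is poorly tolerated by the ketene-acetal diene A4 and by three β-acyloxy ester units. The propargylic CH2 of A3, with an acyloxy group on the next carbon, invites isomerisation to an allenoate and elimination. The least certain step would consume the fully assembled polyester, and no steps are saved, since the same four fragments and ester couplings are needed.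
- Comparison: the chosen route places its uncertainty at step 3, on inexpensive material.

**Alternative 3:** The terminal unit is cut at its C1–C2 bond and its ester C–O bond. In the forward step, the free hydroxyl of the tri-unit alcohol A6 and epoxide A7 are joined by carbonylation under the cobalt catalysis of step 11 to give A8.
- For: it is atom-economic, needs no protecting group on the terminal hydroxyl and would save two to three steps (5, 6 and one benzyl group). On step economy it is stronger.
- Against: this carbonylation is dependable when a simple alcohol is present in large excess. Here the nucleophile is one equivalent of a hindered secondary alcohol bearing four esters. The acylcobalt intermediate is then more likely to close to the β-lactone, or to be captured by the new hydroxyl of A8, which is of the same type as that of A6, so chain growth cannot be stopped cleanly after one unit. Making A6 also costs a protect–deprotect cycle on the inner unit.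
- Comparison: the chosen route builds dimer 14 with defined sequence by two dependable couplings and uses the cobalt chemistry only in its proven regime (step 11).

Key step: step 3

## Route

Step 1
Reactants: 1 2,4-dihydroxybenzoic acid
Product: 2 benzyl 2,4-bis(benzyloxy)benzoate
Conditions: BnBr (3.5 equiv), K2CO3 (4 equiv), DMF, 70 °C
Reagents that add atoms: benzyl bromide, BrCc1ccccc1
Why: Williamson etherification of both phenoxides and SN2 alkylation of the carboxylate; heating in DMF overcomes the hydrogen-bonded 2-hydroxyl.

Step 2
Reactants: 2 benzyl 2,4-bis(benzyloxy)benzoate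
Product: 3 2,4-bis(benzyloxy)benzoic acid
Conditions: KOH, THF/MeOH/H2O, 65 °C; then aq. HCl
Reagents that add atoms: potassium hydroxide, [K+].[OH-]
Why: Saponification; aryl benzyl ethers are inert to hydroxide, so only the ester is cleaved.

Step 3
Reactants: 3 2,4-bis(benzyloxy)benzoic acid; 4 (R)-propylene oxide (3 equiv)
Product: 6 (R)-6,8-bis(benzyloxy)-3-methylisochroman-1-one, via hydroxy acid 5 (not isolated)
Conditions: Pd(OAc)2 (5 mol%), N-acetyl-L-tert-leucine (10 mol%), KOAc (1 equiv), HFIP, sealed vessel, 60 °C
Reagents that add atoms: none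
Why: KOAc turns 3 into its carboxylate, which binds divalent palladium, and concerted metalation-deprotonation at C6, assisted by the N-acetyl amino acid ligand, gives a five-membered palladacycle (Pd, O, carboxyl C, C1, C6). The aryl-palladium bond then attacks the coordinated epoxide 4 at its unsubstituted CH2 carbon in an SN2-type, redox-neutral opening that forms the C6–CH2 bond, and protonolysis of the palladium alkoxide releases hydroxy acid 5 and the catalyst. In the acidic fluoro alcohol 5 lactonises with loss of water, the side-chain oxygen adding to the carboxyl carbon in a 6-exo-trig closure of the only ring formed. The closest known reaction type is the Pd(OAc)2-catalysed ortho C–H alkylation of benzoic acids with terminal epoxides to 3-substituted 3,4-dihydroisocoumarins. No stereocentre is created: the R centre is the epoxide methine, whose C–O bond is never broken, so it is carried in with retention. The step needs site selectivity on the arene, secured because C6 holds the only C–H bond ortho to the carboxyl (C3 and C5 cannot be reached from the bound carboxylate), and regioselectivity in the epoxide, secured by the steric preference of the SN2 attack for the terminal carbon. The benzyl ethers are spectators and keep both phenols from binding palladium.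

Step 4
Reactants: 6 (R)-6,8-bis(benzyloxy)-3-methylisochroman-1-one
Product: 8 allyl 2,4-bis(benzyloxy)-6-[(R)-2-hydroxypropyl]benzoate, via potassium hydroxy carboxylate 7 (not isolated)
Conditions: KOH (1.05 equiv), THF/MeOH/H2O, 50 °C; evaporate to dryness; allyl bromide (1.5 equiv), DMF, 0 °C → rt; used at once
Reagents that add atoms: potassium hydroxide, [K+].[OH-]; allyl bromide, C=CCBr
Why: Lactone saponification gives carboxylate 7, which undergoes SN2 O-alkylation because it is far more nucleophilic than the neutral secondary hydroxyl; with one equivalent of base no alkoxide forms, and the 2,6-disubstituted ester is shielded, so relactonisation should be slow.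

Step 5
Reactants: 9 ethyl (S)-3-hydroxybutanoate
Product: 10 ethyl (S)-3-(benzyloxy)butanoate
Conditions: BnOC(=NH)CCl3 (1.5 equiv), TfOH (cat.), CH2Cl2/cyclohexane, 0 °C → rt
Reagents that add atoms: benzyl 2,2,2-trichloroacetimidate, N=C(OCc1ccccc1)C(Cl)(Cl)Cl
Why: Acid-catalysed benzyl transfer from the trichloroacetimidate; the non-basic medium excludes retro-aldol cleavage and elimination, and the C–O bond at the stereocentre is untouched.

Step 6
Reactants: 10 ethyl (S)-3-(benzyloxy)butanoate
Product: 11 (S)-3-(benzyloxy)butanoic acid
Conditions: LiOH, THF/H2O, 0 °C → rt; then aq. HCl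
Reagents that add atoms: lithium hydroxide, [Li+].[OH-]
Why: Saponification at low temperature; benzyloxide is a poor leaving group, so E1cB elimination should not compete and the S centre is kept.

Step 7
Reactants: 11 (S)-3-(benzyloxy)butanoic acid; 12 tert-butyl (R)-3-hydroxybutanoate
Product: 13 tert-butyl (R)-3-{[(S)-3-(benzyloxy)butanoyl]oxy}butanoate
Conditions: EDC·HCl (1.3 equiv), DMAP (0.2 equiv), CH2Cl2, 0 °C → rt
Reagents that add atoms: none
Why: Steglich esterification; activation is on the acyl side, so the R configuration of alcohol 12 is retained, and the tert-butyl ester is inert.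

Step 8
Reactants: 13 tert-butyl (R)-3-{[(S)-3-(benzyloxy)butanoyl]oxy}butanoate
Product: 14 (R)-3-{[(S)-3-(benzyloxy)butanoyl]oxy}butanoic acid
Conditions: TFA/CH2Cl2 (1:3), 0 °C → rt; co-evaporation with toluene
Reagents that add atoms: none
Why: Acidolysis of the tert-butyl ester by E1 loss of isobutene; the benzyl ether and the internal ester are stable to TFA at room temperature.

Step 9
Reactants: 8 allyl 2,4-bis(benzyloxy)-6-[(R)-2-hydroxypropyl]benzoate; 14 (R)-3-{[(S)-3-(benzyloxy)butanoyl]oxy}butanoic acid
Product: 15 allyl 2,4-bis(benzyloxy)-6-[(2R)-2-({(3R)-3-[((3S)-3-(benzyloxy)butanoyl)oxy]butanoyl}oxy)propyl]benzoate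
Conditions: EDC·HCl (1.5 equiv), DMAP (0.2 equiv), CH2Cl2, 0 °C
Reagents that add atoms: none
Why: Steglich esterification of an unhindered secondary hydroxyl with acyl-side activation, so no stereocentre is touched; low temperature and catalytic DMAP limit E1cB loss of the β-acyloxy group from activated 14 and relactonisation of 8.

Step 10
Reactants: 15 allyl 2,4-bis(benzyloxy)-6-[(2R)-2-({(3R)-3-[((3S)-3-(benzyloxy)butanoyl)oxy]butanoyl}oxy)propyl]benzoate
Product: 16 2,4-bis(benzyloxy)-6-[(2R)-2-({(3R)-3-[((3S)-3-(benzyloxy)butanoyl)oxy]butanoyl}oxy)propyl]benzoic acid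
Conditions: Pd(PPh3)4 (5 mol%), morpholine (5 equiv), THF, rt; wash with aq. KHSO4
Reagents that add atoms: none
Why: Tsuji–Trost deallylation: zerovalent palladium ionises the allyl ester to a π-allyl complex that morpholine captures; benzyl ethers and alkyl esters do not react.

Step 11
Reactants: 17 (R)-benzyl glycidyl ether
Product: 18 methyl (R)-4-(benzyloxy)-3-hydroxybutanoate
Conditions: Co2(CO)8 (5 mol%), 3-hydroxypyridine (10 mol%), CO (40 bar), MeOH/THF, 60 °C
Reagents that add atoms: carbon monoxide, [C-]#[O+]; methanol, CO
Why: Cobalt-catalysed alkoxycarbonylation of a terminal epoxide: tetracarbonylcobaltate opens the epoxide at CH2, carbon monoxide inserts, and methanol in excess cleaves the acylcobalt; the C–O bond at the stereocentre is never broken, so R is retained.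

Step 12
Reactants: 18 methyl (R)-4-(benzyloxy)-3-hydroxybutanoate
Product: 19 benzyl (R)-4-(benzyloxy)-3-hydroxybutanoate
Conditions: BnOH (5 equiv), Ti(OiPr)4 (10 mol%), toluene, 100 °C, volatile alcohols distilled off
Reagents that add atoms: benzyl alcohol, OCc1ccccc1
Why: Titanate-mediated transesterification, a neutral ester exchange that tolerates the free β-hydroxyl without elimination or epimerisation and is driven by removal of methanol.

Step 13
Reactants: 16 2,4-bis(benzyloxy)-6-[(2R)-2-({(3R)-3-[((3S)-3-(benzyloxy)butanoyl)oxy]butanoyl}oxy)propyl]benzoic acid; 19 benzyl (R)-4-(benzyloxy)-3-hydroxybutanoate (1.3 equiv)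
Product: 21 benzyl (3R)-4-(benzyloxy)-3-({2,4-bis(benzyloxy)-6-[(2R)-2-({(3R)-3-[((3S)-3-(benzyloxy)butanoyl)oxy]butanoyl}oxy)propyl]benzoyl}oxy)butanoate, via acid chloride 20 (not isolated)
Conditions: (COCl)2 (1.5 equiv), DMF (cat.), CH2Cl2, 0 °C → rt; evaporate; 19, Et3N (2 equiv), DMAP (cat.), CH2Cl2, 0 °C → rt
Reagents that add atoms: none
Why: Acid chloride formation followed by DMAP-catalysed acylation; a 2-alkoxy-6-alkylbenzoyl chloride is less shielded than a 2,6-dialkyl one and should still acylate a secondary alcohol, and because the acyl side is activated the R centre of 19 is retained.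

Step 14
Reactants: 21 benzyl (3R)-4-(benzyloxy)-3-({2,4-bis(benzyloxy)-6-[(2R)-2-({(3R)-3-[((3S)-3-(benzyloxy)butanoyl)oxy]butanoyl}oxy)propyl]benzoyl}oxy)butanoate
Product: 22 target
Conditions: H2 (1 atm), Pd/C (palladium on carbon, 10% Pd), EtOAc, rt; filtration, reversed-phase purification
Reagents that add atoms: none
Why: Catalytic hydrogenolysis of two aryl benzyl ethers, two alkyl benzyl ethers and one benzyl ester; no stereocentre is benzylic, and the neutral medium avoids acyl migration and lactonisation.

## Compound list

1 | 2,4-dihydroxybenzoic acid | O=C(O)c1ccc(O)cc1O | starting material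
2 | benzyl 2,4-bis(benzyloxy)benzoate | O=C(OCc1ccccc1)c1ccc(OCc2ccccc2)cc1OCc1ccccc1 | intermediate
3 | 2,4-bis(benzyloxy)benzoic acid | O=C(O)c1ccc(OCc2ccccc2)cc1OCc1ccccc1 | intermediate
4 | (R)-propylene oxide | C[C@@H]1CO1 | starting material
5 | 2,4-bis(benzyloxy)-6-[(R)-2-hydroxypropyl]benzoic acid | C[C@@H](O)Cc1cc(OCc2ccccc2)cc(OCc2ccccc2)c1C(=O)O | intermediate
6 | (R)-6,8-bis(benzyloxy)-3-methylisochroman-1-one | C[C@@H]1Cc2cc(OCc3ccccc3)cc(OCc3ccccc3)c2C(=O)O1 | intermediate
7 | potassium 2,4-bis(benzyloxy)-6-[(R)-2-hydroxypropyl]benzoate | C[C@@H](O)Cc1cc(OCc2ccccc2)cc(OCc2ccccc2)c1C(=O)[O-].[K+] | intermediate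
8 | allyl 2,4-bis(benzyloxy)-6-[(R)-2-hydroxypropyl]benzoate | C[C@@H](O)Cc1cc(OCc2ccccc2)cc(OCc2ccccc2)c1C(=O)OCC=C | intermediate
9 | ethyl (S)-3-hydroxybutanoate | C[C@H](O)CC(=O)OCC | starting material
10 | ethyl (S)-3-(benzyloxy)butanoate | C[C@H](OCc1ccccc1)CC(=O)OCC | intermediate
11 | (S)-3-(benzyloxy)butanoic acid | C[C@H](OCc1ccccc1)CC(=O)O | intermediate
12 | tert-butyl (R)-3-hydroxybutanoate | C[C@@H](O)CC(=O)OC(C)(C)C | starting material
13 | tert-butyl (R)-3-{[(S)-3-(benzyloxy)butanoyl]oxy}butanoate | C[C@H](OCc1ccccc1)CC(=O)O[C@H](C)CC(=O)OC(C)(C)C | intermediate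
14 | (R)-3-{[(S)-3-(benzyloxy)butanoyl]oxy}butanoic acid | C[C@H](OCc1ccccc1)CC(=O)O[C@H](C)CC(=O)O | intermediate
15 | allyl 2,4-bis(benzyloxy)-6-[(2R)-2-({(3R)-3-[((3S)-3-(benzyloxy)butanoyl)oxy]butanoyl}oxy)propyl]benzoate | C[C@H](OCc1ccccc1)CC(=O)O[C@H](C)CC(=O)O[C@H](C)Cc1cc(OCc2ccccc2)cc(OCc2ccccc2)c1C(=O)OCC=C | intermediate
16 | 2,4-bis(benzyloxy)-6-[(2R)-2-({(3R)-3-[((3S)-3-(benzyloxy)butanoyl)oxy]butanoyl}oxy)propyl]benzoic acid | C[C@H](OCc1ccccc1)CC(=O)O[C@H](C)CC(=O)O[C@H](C)Cc1cc(OCc2ccccc2)cc(OCc2ccccc2)c1C(=O)O | intermediate
17 | (R)-benzyl glycidyl ether | C1O[C@H]1COCc2ccccc2 | starting material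
18 | methyl (R)-4-(benzyloxy)-3-hydroxybutanoate | O[C@H](CC(=O)OC)COCc1ccccc1 | intermediate
19 | benzyl (R)-4-(benzyloxy)-3-hydroxybutanoate | O[C@H](CC(=O)OCc1ccccc1)COCc1ccccc1 | intermediate
20 | 2,4-bis(benzyloxy)-6-[(2R)-2-({(3R)-3-[((3S)-3-(benzyloxy)butanoyl)oxy]butanoyl}oxy)propyl]benzoyl chloride | C[C@H](OCc1ccccc1)CC(=O)O[C@H](C)CC(=O)O[C@H](C)Cc1cc(OCc2ccccc2)cc(OCc2ccccc2)c1C(=O)Cl | intermediate
21 | benzyl (3R)-4-(benzyloxy)-3-({2,4-bis(benzyloxy)-6-[(2R)-2-({(3R)-3-[((3S)-3-(benzyloxy)butanoyl)oxy]butanoyl}oxy)propyl]benzoyl}oxy)butanoate | C[C@H](OCc1ccccc1)CC(=O)O[C@H](C)CC(=O)O[C@H](C)Cc1cc(OCc2ccccc2)cc(OCc2ccccc2)c1C(=O)O[C@@H](COCc1ccccc1)CC(=O)OCc1ccccc1 | intermediate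
22 | target | C[C@H](O)CC(=O)O[C@H](C)CC(=O)O[C@H](C)Cc1cc(O)cc(O)c1C(=O)O[C@@H](CO)CC(=O)O | target

## Step count and least certain steps

Total: 14 steps. Longest linear sequence: 8 steps (1, 2, 3, 4, 9, 10, 13, 14; the branch 5, 6, 7, 8, 9, 10, 13, 14 is equally long).

**Step 3 (key step).** The ortho benzyloxy group twists the carboxylate and may slow cyclopalladation. Solvolysis of the volatile epoxide in the fluoro alcohol, O-alkylation of the carboxylate by the epoxide, or protodecarboxylation of the electron-rich acid could then outrun C–H alkylation.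

Fallback, setting out from 4 and returning at 6 by way of 5: the aryl Grignard reagent from 1-bromo-3,5-bis(benzyloxy)benzene F1 (Mg, THF) opens 4 at the methylene carbon under CuI catalysis to give (R)-1-[3,5-bis(benzyloxy)phenyl]propan-2-ol F2. N-Bromosuccinimide in MeCN at 0 °C brominates the ring position ortho to the side chain and para to one benzyloxy group, giving (R)-1-[2-bromo-3,5-bis(benzyloxy)phenyl]propan-2-ol F3. Treatment with n-BuLi (2.2 equiv, THF, −78 °C), then CO2 and aq. HCl, gives hydroxy acid 5, which closes to 6 with catalytic TsOH in toluene.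

**Step 4.** The free hydroxyl of 8 may attack the neighbouring allyl ester during work-up, on silica, or under the basic catalysis of step 9, reclosing the lactone with loss of allyl alcohol.

Fallback, setting out from 6 and returning at 16 (8 and 15 are bypassed): the carboxyl is held at the alcohol oxidation level, where it cannot lactonise. LiAlH4 in THF reduces 6 to (R)-1-[3,5-bis(benzyloxy)-2-(hydroxymethyl)phenyl]propan-2-ol F4. TBSCl and imidazole silylate the primary benzylic hydroxyl selectively to give (R)-1-[3,5-bis(benzyloxy)-2-{[(tert-butyldimethylsilyl)oxy]methyl}phenyl]propan-2-ol F5. Steglich coupling with 14 (EDC·HCl, DMAP) gives (2R)-1-[3,5-bis(benzyloxy)-2-{[(tert-butyldimethylsilyl)oxy]methyl}phenyl]propan-2-yl (3R)-3-{[(3S)-3-(benzyloxy)butanoyl]oxy}butanoate F6. Fluoride buffered with acetic acid (TBAF/AcOH, THF) frees the benzylic alcohol (2R)-1-[3,5-bis(benzyloxy)-2-(hydroxymethyl)phenyl]propan-2-yl (3R)-3-{[(3S)-3-(benzyloxy)butanoyl]oxy}butanoate F7. Dess–Martin oxidation gives (2R)-1-[3,5-bis(benzyloxy)-2-formylphenyl]propan-2-yl (3R)-3-{[(3S)-3-(benzyloxy)butanoyl]oxy}butanoate F8, and Pinnick oxidation (NaClO2, NaH2PO4, 2-methyl-2-butene, t-BuOH/H2O) gives 16.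

**Step 13.** Steric shielding of the acid chloride may make acylation slow. Base-induced E1cB elimination of 19 or of the product could then compete, as could attack of the side-chain ester oxygen on the acid chloride (loss of the dimer and return to the lactone).

Fallback, setting out from 16 and returning at 21: the roles are reversed, with the carboxylate as nucleophile in a Mitsunobu reaction that inverts the alcohol. The enantiomeric alcohol is made as in steps 11 and 12 from (S)-benzyl glycidyl ether F9, through methyl (S)-4-(benzyloxy)-3-hydroxybutanoate F10, to benzyl (S)-4-(benzyloxy)-3-hydroxybutanoate F11. Acid 16, F11, PPh3 and diisopropyl azodicarboxylate in toluene at 0 °C should give 21 with inversion to the R ester centre; dehydration of the β-hydroxy ester is the competing path to watch.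

**Step 14.** Cleavage of the two aliphatic benzyl ethers may lag behind the others. During a prolonged reaction or concentration, the aroyl group could migrate from O3 to the freed primary hydroxyl, or the freed hydroxy acid could lactonise.

Fallback, setting out from 21 and returning at 22, with no new compound: non-reductive Lewis-acid debenzylation with BCl3 and pentamethylbenzene as cation scavenger in CH2Cl2 at −78 °C, quenched cold into pH 7 buffer.

## Further compounds

F1 | step 3 | 1-bromo-3,5-bis(benzyloxy)benzene | Brc1cc(OCc2ccccc2)cc(OCc2ccccc2)c1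
F2 | step 3 | (R)-1-[3,5-bis(benzyloxy)phenyl]propan-2-ol | C[C@@H](O)Cc1cc(OCc2ccccc2)cc(OCc2ccccc2)c1
F3 | step 3 | (R)-1-[2-bromo-3,5-bis(benzyloxy)phenyl]propan-2-ol | C[C@@H](O)Cc1cc(OCc2ccccc2)cc(OCc2ccccc2)c1Br
F4 | step 4 | (R)-1-[3,5-bis(benzyloxy)-2-(hydroxymethyl)phenyl]propan-2-ol | C[C@@H](O)Cc1cc(OCc2ccccc2)cc(OCc2ccccc2)c1CO
F5 | step 4 | (R)-1-[3,5-bis(benzyloxy)-2-{[(tert-butyldimethylsilyl)oxy]methyl}phenyl]propan-2-ol | C[C@@H](O)Cc1cc(OCc2ccccc2)cc(OCc2ccccc2)c1CO[Si](C)(C)C(C)(C)C
F6 | step 4 | (2R)-1-[3,5-bis(benzyloxy)-2-{[(tert-butyldimethylsilyl)oxy]methyl}phenyl]propan-2-yl (3R)-3-{[(3S)-3-(benzyloxy)butanoyl]oxy}butanoate | C[C@H](OCc1ccccc1)CC(=O)O[C@H](C)CC(=O)O[C@H](C)Cc1cc(OCc2ccccc2)cc(OCc2ccccc2)c1CO[Si](C)(C)C(C)(C)C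
F7 | step 4 | (2R)-1-[3,5-bis(benzyloxy)-2-(hydroxymethyl)phenyl]propan-2-yl (3R)-3-{[(3S)-3-(benzyloxy)butanoyl]oxy}butanoate | C[C@H](OCc1ccccc1)CC(=O)O[C@H](C)CC(=O)O[C@H](C)Cc1cc(OCc2ccccc2)cc(OCc2ccccc2)c1CO
F8 | step 4 | (2R)-1-[3,5-bis(benzyloxy)-2-formylphenyl]propan-2-yl (3R)-3-{[(3S)-3-(benzyloxy)butanoyl]oxy}butanoate | C[C@H](OCc1ccccc1)CC(=O)O[C@H](C)CC(=O)O[C@H](C)Cc1cc(OCc2ccccc2)cc(OCc2ccccc2)c1C=O
F9 | step 13 | (S)-benzyl glycidyl ether | C1O[C@@H]1COCc2ccccc2
F10 | step 13 | methyl (S)-4-(benzyloxy)-3-hydroxybutanoate | O[C@@H](CC(=O)OC)COCc1ccccc1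
F11 | step 13 | benzyl (S)-4-(benzyloxy)-3-hydroxybutanoate | O[C@@H](CC(=O)OCc1ccccc1)COCc1ccccc1
F0 | step 14 | none | none
A1 | alternative 1 | (R)-6-[6-(tert-butyldimethylsilyloxy)-2,4-dioxoheptyl]-2,2-dimethyl-4H-1,3-dioxin-4-one | CC(C)(C)[Si](C)(C)O[C@H](C)CC(=O)CC(=O)CC1=CC(=O)OC(C)(C)O1
A2 | alternative 1 | benzyl (R)-4-(benzyloxy)-3-[2,4-dihydroxy-6-[(R)-2-(tert-butyldimethylsilyloxy)propyl]benzoyloxy]butanoate | CC(C)(C)[Si](C)(C)O[C@H](C)Cc1cc(O)cc(O)c1C(=O)O[C@@H](COCc1ccccc1)CC(=O)OCc1ccccc1
A3 | alternative 2 | benzyl (3R)-4-(benzyloxy)-3-{[(5R)-5-({(3R)-3-[((3S)-3-(benzyloxy)butanoyl)oxy]butanoyl}oxy)hex-2-ynoyl]oxy}butanoate | C[C@H](OCc1ccccc1)CC(=O)O[C@H](C)CC(=O)O[C@H](C)CC#CC(=O)O[C@@H](COCc1ccccc1)CC(=O)OCc1ccccc1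
A4 | alternative 2 | 1-methoxy-1,3-bis(trimethylsilyloxy)buta-1,3-diene | COC(O[Si](C)(C)C)=CC(=C)O[Si](C)(C)C
A5 | alternative 2 | tri-O-benzyl derivative of the target (phenols free) | C[C@H](OCc1ccccc1)CC(=O)O[C@H](C)CC(=O)O[C@H](C)Cc1cc(O)cc(O)c1C(=O)O[C@@H](COCc1ccccc1)CC(=O)OCc1ccccc1
A6 | alternative 3 | benzyl (3R)-4-(benzyloxy)-3-({2,4-bis(benzyloxy)-6-[(2R)-2-{[(3R)-3-hydroxybutanoyl]oxy}propyl]benzoyl}oxy)butanoate | C[C@@H](O)CC(=O)O[C@H](C)Cc1cc(OCc2ccccc2)cc(OCc2ccccc2)c1C(=O)O[C@@H](COCc1ccccc1)CC(=O)OCc1ccccc1
A7 | alternative 3 | (S)-propylene oxide | C[C@H]1CO1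
A8 | alternative 3 | tetra-O-benzyl derivative of the target (terminal hydroxyl free) | C[C@H](O)CC(=O)O[C@H](C)CC(=O)O[C@H](C)Cc1cc(OCc2ccccc2)cc(OCc2ccccc2)c1C(=O)O[C@@H](COCc1ccccc1)CC(=O)OCc1ccccc1
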